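**Retrosynthetic overview**

1. Target: furo[3,2-b]pyran-5-one. Ring A is the tetrahydrofuran (O1, C2, C3, C3a, C7a, all four substituents cis); ring B is the dihydropyranone (C3a, O4, C5, C6, C7, C7a). The side chain on C2 is C1'=C2' (E), C3'–OH, C4'–OBz, C5' methyl.
2. Key disconnection C2'–C3': the allylic carbinol C1'=C2'–C3'(OH), flanked by ring-A carbon C2 and by the benzoyloxy stereocentre C4', is the retron of a nickel-catalysed reductive alkyne–aldehyde–silane coupling. It is cut to a terminal alkyne on C2 of ring A and (R)-2-(benzoyloxy)propanal.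
3. Ring A is present from the start: C2, C3, C3a and C7a are C1–C4 of D-mannofuranose (all-cis). C2 is set by alkynylation of the mannono-1,4-lactone and face-selective silane reduction of the hemiketal.
4. Ring B is closed last: cleavage of the mannose C5–C6 bond unmasks the C7 aldehyde, (Z)-olefination adds C6 and C5, and acid closes the lactone through O4 (mannose O3) while all protecting groups fall.
5. The aldehyde comes from (R)-but-3-en-2-ol by benzoylation and ozonolysis. Order of events: ring A (chiral pool), fragment union, ring B.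

Key step: step 6

Remark: hemiketal 3 forms as an anomeric mixture; both anomers ionise to the same oxocarbenium ion, so its C1 configuration is left open. Sugar locants are used for the mannose-derived intermediates.

**Step 1**
Reactants: 1 2,3:5,6-di-O-isopropylidene-α-D-mannofuranose
Product: 2 2,3:5,6-di-O-isopropylidene-D-mannono-1,4-lactone
Conditions: Ac2O, DMSO, rt
Reagents that add atoms: none
Why: Albright–Goldman oxidation of the lactol to the γ-lactone runs under non-acidic conditions that leave both acetonides and all stereocentres untouched.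

**Step 2**
Reactants: 2 2,3:5,6-di-O-isopropylidene-D-mannono-1,4-lactone
Product: 3 1-C-ethynyl-2,3:5,6-di-O-isopropylidene-D-mannofuranose (hemiketal, anomeric mixture)
Conditions: HC≡CMgBr, THF, −78 to −20 °C; then aq. NH4Cl
Reagents that add atoms: ethynylmagnesium bromide, C#C[Mg]Br
Why: Addition of the alkynyl Grignard reagent to the γ-lactone carbonyl should stop at the tetrahedral magnesium alkoxide at low temperature and give the hemiketal on protonation (first half of a lactone-based C-glycoside synthesis), with no existing stereocentre affected.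

**Step 3**
Reactants: 3 1-C-ethynyl-2,3:5,6-di-O-isopropylidene-D-mannofuranose
Product: 5 (2,3:5,6-di-O-isopropylidene-β-D-mannofuranosyl)ethyne (ethynyl cis to the 2,3-acetonide and to the C4 side chain), via oxocarbenium ion pair 4 (not isolated)
Conditions: Et3SiH, BF3·OEt2, CH2Cl2/MeCN, −78 to −40 °C; then aq. NaHCO3
Reagents that add atoms: none
Why: BF3·OEt2 ionises the hemiketal to the alkyne-conjugated, cis-fused bicyclic oxocarbenium ion 4 and Et3SiH should deliver hydride to its convex α-face, anti to the 2,3-acetonide and the C4 dioxolanyl group (ionic hydrogenation of a ketofuranose hemiketal, as in C-alkynyl glycoside synthesis), so the ethynyl group is left cis to both and the future C2 stereocentre is set.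

**Step 4**
Reactants: 6 (R)-but-3-en-2-ol
Product: 7 (R)-but-3-en-2-yl benzoate
Conditions: BzCl, pyridine, DMAP (cat.), CH2Cl2, 0 °C to rt
Reagents that add atoms: benzoyl chloride, O=C(Cl)c1ccccc1
Why: DMAP-catalysed acylation of the secondary alcohol installs the benzoate of the target without touching the stereocentre (future C4').

**Step 5**
Reactants: 7 (R)-but-3-en-2-yl benzoate
Product: 9 (R)-2-(benzoyloxy)propanal, via ozonide 8 (not isolated)
Conditions: O3, CH2Cl2, −78 °C; then Me2S, −78 °C to rt; used crude
Reagents that add atoms: ozone, [O-][O+]=O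
Why: Criegee ozonolysis of the terminal alkene and reductive cleavage of ozonide 8 with Me2S should give the α-benzoyloxy aldehyde under neutral conditions that do not enolise the stereocentre.

**Step 6**
Reactants: 5 (2,3:5,6-di-O-isopropylidene-β-D-mannofuranosyl)ethyne; 9 (R)-2-(benzoyloxy)propanal
Product: 10 (1E,3S,4R)-4-(benzoyloxy)-3-[(tert-butyldimethylsilyl)oxy]-1-(2,3:5,6-di-O-isopropylidene-β-D-mannofuranosyl)pent-1-ene
Conditions: Ni(cod)2 (10 mol %), 1,3-dimesitylimidazolium chloride (10 mol %), KOt-Bu (10 mol %), t-BuMe2SiH (2 equiv), THF, rt, slow addition of 5 and 9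
Reagents that add atoms: tert-butyldimethylsilane, C[SiH](C)C(C)(C)C
Why: Zerovalent nickel carrying the N-heterocyclic carbene binds the terminal alkyne of 5 and the aldehyde of 9 and undergoes oxidative cyclisation, a formal (2+2+1) union at the metal, to a five-membered oxanickelacyclopentene in which the new C2'–C3' bond joins the unsubstituted alkyne terminus to the carbonyl carbon; σ-bond metathesis of the Ni–O bond with the silane and C–H reductive elimination then release the (E)-allylic silyl ether and return the catalyst. The closest known reaction type is the nickel/carbene-catalysed three-component reductive coupling of terminal alkynes, aldehydes and trialkylsilanes (Montgomery type), including its anti-selective use with α-oxygenated aldehydes. No ring of the target is closed here; the only ring formed is the transient metallacycle, closed by oxidative cyclisation and opened again within the same turnover. The new C3' stereocentre is controlled by the C4' benzoyloxy stereocentre of 9 through a polar Felkin–Anh arrangement (C–OBz bond antiperiplanar to the forming bond, no chelation at the carbene-ligated metal), which should place C3'–O and C4'–O anti, and the (E)-geometry follows from syn delivery of carbon and hydrogen across the alkyne. The step needs regioselectivity (secured by the terminal alkyne, whose substituted carbon stays on nickel), chemoselectivity (secured by running it before any enoate exists, with acetonides and the benzoate as the only other functions) and protection of the new hydroxyl against 1,2-benzoyl migration (secured because the oxygen leaves the metal directly as its silyl ether).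

**Step 7**
Reactants: 10 (1E,3S,4R)-4-(benzoyloxy)-3-[(tert-butyldimethylsilyl)oxy]-1-(2,3:5,6-di-O-isopropylidene-β-D-mannofuranosyl)pent-1-ene
Product: 12 C5 aldehyde (2,3-O-isopropylidene tetrahydrofuran carrying formyl, acetonide and the silylated side chain all cis), via 5,6-diol 11 (not isolated)
Conditions: H5IO6, EtOAc, rt
Reagents that add atoms: none
Why: Periodic acid should hydrolyse only the terminal 5,6-dioxolane and cleave the liberated 1,2-diol in the same pot (Malaprade glycol cleavage of the mannose C5–C6 bond), while the cis-fused 2,3-acetonide, the silyl ether and the benzoate stay and the α-alkoxy aldehyde carbon is not epimerised.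

**Step 8**
Reactants: 12 C5 aldehyde
Product: 13 methyl (Z)-enoate (methyl (Z)-3-substituted acrylate on C4 of the 2,3-O-isopropylidene tetrahydrofuran)
Conditions: (CF3CH2O)2P(O)CH2CO2Me, KN(SiMe3)2, 18-crown-6, THF, −78 °C
Reagents that add atoms: methyl bis(2,2,2-trifluoroethyl)phosphonoacetate, COC(=O)CP(=O)(OCC(F)(F)F)OCC(F)(F)F
Why: The Still–Gennari variant of the Horner–Wadsworth–Emmons reaction should give the (Z)-enoate kinetically through fast collapse of the syn-oxaphosphetane, at a temperature where the α-alkoxy aldehyde does not epimerise and the benzoate is not attacked.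

**Step 9**
Reactants: 13 methyl (Z)-enoate
Product: 15 (2S,3R,3aR,7aR)-2-[(1E,3S,4R)-4-(benzoyloxy)-3-hydroxypent-1-en-1-yl]-3-hydroxy-2,3,3a,7a-tetrahydro-5H-furo[3,2-b]pyran-5-one (CNP0143030.1), via seco triol ester 14 (not isolated)
Conditions: TFA/H2O (9:1), 0 °C to rt
Reagents that add atoms: none
Why: Aqueous trifluoroacetic acid should hydrolyse the acetonide and the allylic silyl ether, after which the freed O3–H, held cis to the (Z)-enoate, closes ring B by 6-exo-trig lactonisation and leaves O2–H as the free C3 hydroxyl, with all six stereocentres untouched.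

**Compound list**

1 | 2,3:5,6-di-O-isopropylidene-α-D-mannofuranose | O[C@H]1O[C@H]([C@H]2COC(C)(C)O2)[C@@H]2OC(C)(C)O[C@H]12 | starting material
2 | 2,3:5,6-di-O-isopropylidene-D-mannono-1,4-lactone | O=C1O[C@H]([C@H]2COC(C)(C)O2)[C@@H]2OC(C)(C)O[C@H]12 | intermediate
3 | 1-C-ethynyl-2,3:5,6-di-O-isopropylidene-D-mannofuranose (anomeric mixture) | C#CC1(O)O[C@H]([C@H]2COC(C)(C)O2)[C@@H]2OC(C)(C)O[C@H]12 | intermediate
4 | 1-C-ethynyl-2,3:5,6-di-O-isopropylidene-D-mannofuranosylium hydroxytrifluoroborate (oxocarbenium ion pair) | C#CC1=[O+][C@H]([C@H]2COC(C)(C)O2)[C@@H]2OC(C)(C)O[C@H]12.O[B-](F)(F)F | intermediate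
5 | (2,3:5,6-di-O-isopropylidene-β-D-mannofuranosyl)ethyne | C#C[C@@H]1O[C@H]([C@H]2COC(C)(C)O2)[C@@H]2OC(C)(C)O[C@H]12 | intermediate
6 | (R)-but-3-en-2-ol | C[C@@H](O)C=C | starting material
7 | (R)-but-3-en-2-yl benzoate | C[C@@H](OC(=O)c1ccccc1)C=C | intermediate
8 | (1R)-1-(1,2,4-trioxolan-3-yl)ethyl benzoate (ozonide) | C[C@@H](OC(=O)c1ccccc1)C1OCOO1 | intermediate
9 | (R)-2-(benzoyloxy)propanal | C[C@@H](OC(=O)c1ccccc1)C=O | intermediate
10 | (1E,3S,4R)-4-(benzoyloxy)-3-[(tert-butyldimethylsilyl)oxy]-1-(2,3:5,6-di-O-isopropylidene-β-D-mannofuranosyl)pent-1-ene | C[C@@H](OC(=O)c1ccccc1)[C@@H](O[Si](C)(C)C(C)(C)C)/C=C/[C@@H]1O[C@H]([C@H]2COC(C)(C)O2)[C@@H]2OC(C)(C)O[C@H]12 | intermediate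
11 | 5,6-diol of 10 (2,3-O-isopropylidene retained) | C[C@@H](OC(=O)c1ccccc1)[C@@H](O[Si](C)(C)C(C)(C)C)/C=C/[C@@H]1O[C@H]([C@H](O)CO)[C@@H]2OC(C)(C)O[C@H]12 | intermediate
12 | C5 aldehyde (formyl, 2,3-acetonide and side chain all cis on the tetrahydrofuran) | C[C@@H](OC(=O)c1ccccc1)[C@@H](O[Si](C)(C)C(C)(C)C)/C=C/[C@@H]1O[C@H](C=O)[C@@H]2OC(C)(C)O[C@H]12 | intermediate
13 | methyl (Z)-enoate of 12 | C[C@@H](OC(=O)c1ccccc1)[C@@H](O[Si](C)(C)C(C)(C)C)/C=C/[C@@H]1O[C@H](/C=C\C(=O)OC)[C@@H]2OC(C)(C)O[C@H]12 | intermediate
14 | seco triol ester: methyl (Z)-3-{all-cis-3,4-dihydroxy-5-[(1E,3S,4R)-4-(benzoyloxy)-3-hydroxypent-1-enyl]tetrahydrofuran-2-yl}acrylate | C[C@@H](OC(=O)c1ccccc1)[C@@H](O)/C=C/[C@@H]1O[C@H](/C=C\C(=O)OC)[C@H](O)[C@@H]1O | intermediate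
15 | (2S,3R,3aR,7aR)-2-[(1E,3S,4R)-4-(benzoyloxy)-3-hydroxypent-1-en-1-yl]-3-hydroxy-2,3,3a,7a-tetrahydro-5H-furo[3,2-b]pyran-5-one | C[C@@H](OC(=O)c1ccccc1)[C@@H](O)/C=C/[C@@H]1O[C@@H]2C=CC(=O)O[C@@H]2[C@@H]1O | target

**Summary**

Total step count: 9. Longest linear sequence: 7 steps (steps 1, 2, 3, 6, 7, 8, 9); steps 4 and 5 form the short aldehyde branch.

**Steps most likely to fail**

Step 6 (key step). What may go wrong: oligomerisation of the terminal alkyne at nickel, β-elimination of the ring oxygen from the alkenylnickel intermediate, or weak Felkin control at the α-benzoyloxy aldehyde. Fallback, replacing nickel catalysis by stoichiometric chromium chemistry: set out from 5. Hydrostannation with Bu3SnH and Pd(PPh3)2Cl2 (THF, rt) should give the (E)-alkenylstannane F1. Iododestannylation (I2, CH2Cl2, 0 °C) should give the (E)-alkenyl iodide F2. A Nozaki–Hiyama–Kishi coupling of F2 with 9 (CrCl2, NiCl2 cat., DMSO/THF, rt) should give the allylic alcohol F3, again anti by Felkin–Anh control, which a chiral sulfonamide ligand on chromium can reinforce. Silylation (t-BuMe2SiCl, imidazole, DMF) returns to the route at 10.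

Step 3. What may go wrong: hydride delivery from the concave face, or loss of the terminal acetonide under the Lewis acid. Fallback, ring closure by substitution instead of oxocarbenium reduction: set out from 1, so that steps 1 and 2 are not needed. Addition of HC≡CMgBr (THF, 0 °C to rt) to the open aldehyde form of the lactol should give the 1,2-anti propargylic diol 1,2-dideoxy-4,5:7,8-di-O-isopropylidene-D-glycero-D-talo-oct-1-ynitol F4 (alkoxide-directed addition typical of 2,3-O-isopropylidene furanoses). TsCl in pyridine should sulfonylate the more accessible propargylic hydroxyl to the propargylic tosylate F5 (not isolated). O4 then displaces it with inversion (5-exo-tet), which places the alkyne cis to the acetonide and rejoins the route at 5.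

Step 9. What may go wrong: acid-promoted 1,2-benzoyl migration or allylic ionisation once the C3' hydroxyl is free, or sluggish cleavage of the silyl ether. Fallback, staged deprotection with fluoride instead of one-pot acid: set out from 13. 80% aqueous AcOH at 60 °C should remove the acetonide and close the lactone while the silyl ether stays on, giving the silyl-protected lactone F6. Buffered HF·pyridine/pyridine in THF at 0 °C then frees the C3' hydroxyl and reaches 15.

**Further compounds**

F1 | step 6 | (E)-2-(tributylstannyl)vinyl C-glycoside of 2,3:5,6-di-O-isopropylidene-β-D-mannofuranose | CCCC[Sn](CCCC)(CCCC)/C=C/[C@@H]1O[C@H]([C@H]2COC(C)(C)O2)[C@@H]2OC(C)(C)O[C@H]12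
F2 | step 6 | (E)-2-iodovinyl C-glycoside of 2,3:5,6-di-O-isopropylidene-β-D-mannofuranose | I/C=C/[C@@H]1O[C@H]([C@H]2COC(C)(C)O2)[C@@H]2OC(C)(C)O[C@H]12
F3 | step 6 | (1E,3S,4R)-4-(benzoyloxy)-1-(2,3:5,6-di-O-isopropylidene-β-D-mannofuranosyl)pent-1-en-3-ol | C[C@@H](OC(=O)c1ccccc1)[C@@H](O)/C=C/[C@@H]1O[C@H]([C@H]2COC(C)(C)O2)[C@@H]2OC(C)(C)O[C@H]12
F4 | step 3 | 1,2-dideoxy-4,5:7,8-di-O-isopropylidene-D-glycero-D-talo-oct-1-ynitol (1,2-anti propargylic diol) | C#C[C@@H](O)[C@H]1OC(C)(C)O[C@H]1[C@H](O)[C@H]1COC(C)(C)O1
F5 | step 3 | 3-O-(p-toluenesulfonyl) derivative of F4 (propargylic tosylate) | C#C[C@@H](OS(=O)(=O)c1ccc(C)cc1)[C@H]1OC(C)(C)O[C@H]1[C@H](O)[C@H]1COC(C)(C)O1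
F6 | step 9 | 3'-O-(tert-butyldimethylsilyl) ether of 15 | C[C@@H](OC(=O)c1ccccc1)[C@@H](O[Si](C)(C)C(C)(C)C)/C=C/[C@@H]1O[C@@H]2C=CC(=O)O[C@@H]2[C@@H]1O
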